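**Plan**
1. Retrosynthetic cuts: the C3–O acyl bond; N1–C8a (ring closure); C2–CH3 and C2–C3; C4–C4a and C5–C1'; C3'–C4' of the side chain.
2. Enabling feature: in the piperidine ring the carbon run C3–C4–C4a–C8a carries a heteroatom at each end (O on C3, N1 on C8a), and C2 is bonded to C3. The ring is therefore the oxidised, ring-expanded form of a 2-(1-aminoethyl)furan fused to the carbocycle at C4a–C8a.
3. Forward order: the side chain is made first. It is joined at C5 to purchased cyclohexenone (the carbocycle) in the same operation that places an allyl group on C4a. The allyl ketone is folded into a temporary furan, then C2, its methyl group and N1 are added. Oxidative ring expansion with ionic reduction closes N1–C8a, so the piperidine is the last ring.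
4. Stereochemistry: C5' comes from (R)-2-propyloxirane, C5 from a chiral copper catalyst and C2 from the tert-butanesulfinamide auxiliary. C8a (axial hydride, syn to the pseudoaxial C2 methyl), C3 (hydride anti to that methyl) and C4a (hydrogenation directed by O3–H) are relayed inside the new ring.

Key step: step 9

Remark: the target is read as (2S,3S,4aR,5R,8aS,5'R), a cis-fused ring system with 2,3-cis and 2,8a-trans relationships and an all-cis carbocycle. Decahydroquinoline numbering (N1, C2–C4, C4a, C5–C8, C8a, chain C1'–C8') is used for every intermediate. (R)-2-propyloxirane is taken as a catalogue compound. TBS = tert-butyldimethylsilyl, Bus = tert-butylsulfonyl.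

**Step 1**
Reactants: 1 (R)-2-propyloxirane; 2 allylmagnesium bromide
Product: 3 (R)-oct-7-en-4-ol
Conditions: CuI (10 mol %), THF, −30 → 0 °C; H2O work-up
Reagents that add atoms: none
Why: Copper-catalysed SN2 opening of a terminal epoxide by a Grignard reagent takes place at the unsubstituted carbon, so the C–O stereocentre of 1 is untouched and becomes C5' (R).

**Step 2**
Reactants: 3 (R)-oct-7-en-4-ol
Product: 4 (R)-tert-butyl(dimethyl)(oct-7-en-4-yloxy)silane
Conditions: TBSCl, imidazole, DMF, rt
Reagents that add atoms: tert-butyldimethylsilyl chloride CC(C)(C)[Si](C)(C)Cl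
Why: Imidazole-promoted silylation of a secondary alcohol gives an ether that tolerates organometallics, peracid, BF3 at low temperature and hydrogenation, and that falls in the final acid step.

**Step 3**
Reactants: 4 (R)-tert-butyl(dimethyl)(oct-7-en-4-yloxy)silane (two equivalents)
Product: 6 bis[(5R)-5-(TBSO)octyl]zinc, via alkyldiethylborane 5 (not isolated)
Conditions: Et2BH (from BH3·SMe2 + 2 Et3B), Et2O, 0 °C → rt; Et2Zn, 0 °C; volatiles off in vacuo; residue taken up in toluene
Reagents that add atoms: diethylborane CCBCC (stays only in 5); diethylzinc CC[Zn]CC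
Why: Anti-Markovnikov hydroboration of the terminal alkene followed by boron–zinc exchange, driven by removal of volatile Et3B, is the standard entry to functionalised primary dialkylzincs and leaves the silyl ether and C5' alone.

**Step 4**
Reactants: 6 bis[(5R)-5-(TBSO)octyl]zinc; 7 cyclohex-2-en-1-one; 8 allyl acetate
Product: 10 (2S,3R)-2-allyl-3-[(5R)-5-(TBSO)octyl]cyclohexan-1-one, via zinc enolate 9 (not isolated)
Conditions: Cu(OTf)2 (2 mol %), O,O'-[(R)-1,1'-binaphthalene-2,2'-diyl] N,N-bis[(S)-1-phenylethyl]phosphoramidite (4 mol %), toluene, −30 °C; then Pd(PPh3)4 (4 mol %), 8, 0 °C; H2O work-up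
Reagents that add atoms: none
Why: Copper/phosphoramidite-catalysed enantioselective conjugate addition of a dialkylzinc sets C5 (R) under ligand control (the mirror-image ligand belongs to the 3S series), and the regiodefined zinc enolate is caught at C4a by Tsuji–Trost allylation anti to the new chain, a C4a configuration that step 5 erases.

**Step 5**
Reactants: 10 (2S,3R)-2-allyl-3-[(5R)-5-(TBSO)octyl]cyclohexan-1-one
Product: 12 (4R)-4-[(5R)-5-(TBSO)octyl]-4,5,6,7-tetrahydro-1-benzofuran, via keto aldehyde 11 (not isolated)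
Conditions: O3, CH2Cl2, −78 °C; Me2S, → rt; solvent swap; pyridinium p-toluenesulfonate (10 mol %), 4 Å MS, toluene, 60 °C
Reagents that add atoms: ozone [O-][O+]=O
Why: Ozonolysis of the only alkene gives a 1,4-keto aldehyde that undergoes Paal–Knorr cyclodehydration to the fused furan, which flattens C4a, leaves C5 untouched and installs the temporary ring that step 9 consumes.

**Step 6**
Reactants: 12 (4R)-4-[(5R)-5-(TBSO)octyl]-4,5,6,7-tetrahydro-1-benzofuran
Product: 14 (4R)-4-[(5R)-5-(TBSO)octyl]-4,5,6,7-tetrahydro-1-benzofuran-2-carbaldehyde, via 2-lithiofuran 13 (not isolated)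
Conditions: n-BuLi, THF, 0 °C; DMF, −78 °C → rt; H2O work-up
Reagents that add atoms: n-butyllithium CCCC[Li] (lithium only in 13); N,N-dimethylformamide CN(C)C=O
Why: α-Lithiation of a furan can occur only at the single free α-position (future C3), and formylation with DMF adds the carbon that becomes C2.

**Step 7**
Reactants: 14 (4R)-4-[(5R)-5-(TBSO)octyl]-4,5,6,7-tetrahydro-1-benzofuran-2-carbaldehyde; 15 (R)-2-methylpropane-2-sulfinamide
Product: 16 (R,E)-N-{[(4R)-4-[(5R)-5-(TBSO)octyl]-4,5,6,7-tetrahydro-1-benzofuran-2-yl]methylidene}-2-methylpropane-2-sulfinamide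
Conditions: Ti(OEt)4, THF, rt
Reagents that add atoms: none
Why: Ti(OEt)4-mediated condensation of an aryl aldehyde with tert-butanesulfinamide gives the (E)-sulfinyl aldimine without touching sulfur or C5.

**Step 8**
Reactants: 16 (R,E)-sulfinyl aldimine
Product: 17 (R)-N-{(1S)-1-[(4R)-4-[(5R)-5-(TBSO)octyl]-4,5,6,7-tetrahydro-1-benzofuran-2-yl]ethyl}-2-methylpropane-2-sulfinamide
Conditions: MeMgBr, CH2Cl2, −48 °C; H2O work-up
Reagents that add atoms: methylmagnesium bromide C[Mg]Br
Why: 1,2-Addition of a Grignard reagent to an N-tert-butanesulfinyl aldimine in a non-coordinating solvent runs through the six-membered magnesium chelate with tert-butyl equatorial, which for the (R)-sulfinyl (E)-aldimine sends methyl to the face that gives C2 (S).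

**Step 9**
Reactants: 17 (R)-sulfinamide of the (1S)-1-(furan-2-yl)ethylamine
Product: 22 (2S,5R,8aS)-1-Bus-5-[(5R)-5-(TBSO)octyl]-2-methyl-1,5,6,7,8,8a-hexahydroquinolin-3(2H)-one, via tert-butylsulfonamide 18 (not isolated), via Z-enedione 19 (not isolated), via hemiaminal 20 (not isolated), via N-sulfonyliminium ion 21 (not isolated)
Conditions: mCPBA (2.2 equiv), CH2Cl2, 0 °C → rt; aq NaHCO3 wash, dry; crude solution, Et3SiH (5 equiv), BF3·OEt2 (2 equiv), CH2Cl2, −78 → −40 °C
Reagents that add atoms: 3-chloroperoxybenzoic acid O=C(OO)c1cccc(Cl)c1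
Why: One equivalent of peracid takes the sulfinamide to tert-butylsulfonamide 18 and a second oxidises the electron-rich trisubstituted furan, which opens to Z-enedione 19; the sulfonamide nitrogen adds to the C8a ketone to give hemiaminal 20, BF3 ionises 20 to N-sulfonyliminium ion 21, and Et3SiH transfers hydride to C8a. The closest known reaction types are the aza-Achmatowicz oxidative ring expansion of furfuryl sulfonamides, the silane reduction of the resulting cyclic N,O-acetals, and the axial hydride reduction of 2,6-dialkyl N-acyliminium ions to trans-2,6-piperidines. The piperidine ring closes by 6-exo-trig attack of N1 on the C8a carbonyl while the temporary furan ring is opened. The one new stereocentre, C8a, is controlled by C2 and C5 together: A(1,3) strain against the sulfonyl group holds the C2 methyl pseudoaxial, stereoelectronically favoured axial attack then places H8a on the methyl face (the 2,8a-trans relationship), and attack on the other face would force the C5 chain axial and 1,3 to the incoming silane. Chemoselective oxidation is secured because sulfur and the furan are the only oxidisable sites; the meeting of N1 and C8a is secured because the Z geometry is inherited from the furan, an E isomer would press the acyl group against C5, and the C3 carbonyl is out of reach of N1; hydride capture at C8a rather than at C4 is secured because C4 is alpha to the ketone and carries little positive charge. The product keeps the C3 ketone and the C4=C4a alkene, the two handles through which steps 10 and 11 relay C2 to C3 and C4a.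

**Step 10**
Reactants: 22 (2S,5R,8aS)-enone
Product: 23 (2S,3S,5R,8aS)-1-Bus-5-[(5R)-5-(TBSO)octyl]-2-methyl-1,2,3,5,6,7,8,8a-octahydroquinolin-3-ol
Conditions: NaBH4, CeCl3·7H2O, MeOH, −78 °C
Reagents that add atoms: none
Why: Luche 1,2-reduction delivers hydride to C3 from the face opposite the pseudoaxial C2 methyl, so O3 ends up cis to the methyl group (3S).

**Step 11**
Reactants: 23 (2S,3S,5R,8aS)-allylic alcohol
Product: 24 (2S,3S,4aR,5R,8aS)-1-Bus-5-[(5R)-5-(TBSO)octyl]-2-methyldecahydroquinolin-3-ol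
Conditions: H2 (10 bar), [Ir(cod)(PCy3)(py)]PF6 (10 mol %), CH2Cl2, rt
Reagents that add atoms: none
Why: Hydroxyl-directed homogeneous hydrogenation binds the cationic iridium centre to the allylic O3–H and adds H2 to C4=C4a on that face, which sets C4a (R) with H4a cis to H8a and H5, that is, the cis ring fusion and the all-cis carbocycle.

**Step 12**
Reactants: 24 (2S,3S,4aR,5R,8aS)-alcohol; 25 (E)-oct-2-enoic acid
Product: 26 (2S,3S,4aR,5R,8aS)-1-Bus-5-[(5R)-5-(TBSO)octyl]-2-methyldecahydroquinolin-3-yl (E)-oct-2-enoate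
Conditions: DCC, DMAP (20 mol %), CH2Cl2, 0 °C → rt
Reagents that add atoms: none
Why: Steglich esterification acylates the only free hydroxyl group with retention at C3 and, being free of strong base, keeps the E-2-enoate conjugated.

**Step 13**
Reactants: 26 N-Bus O-TBS ester
Product: 28 (2S,3S,4aR,5R,8aS)-5-[(5R)-5-hydroxyoctyl]-2-methyldecahydroquinolin-3-yl (E)-oct-2-enoate, via amine silyl ether 27 (not isolated)
Conditions: TfOH (0.1 M), anisole, CH2Cl2, 0 °C; then H2O/MeCN, rt; aq NaHCO3
Reagents that add atoms: none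
Why: Acidolysis of the tert-butylsulfonamide (loss of the tert-butyl cation to anisole, then of SO2, helped by relief of strain at the hindered nitrogen) and acid hydrolysis of the silyl ether touch no stereocentre, while the enoate is inert and the protonated amine cannot take part in an O-to-N acyl shift.

**Compound list**
1 | (R)-2-propyloxirane | CCC[C@@H]1CO1 | starting material
2 | allylmagnesium bromide | C=CC[Mg]Br | starting material
3 | (R)-oct-7-en-4-ol | C=CCC[C@H](O)CCC | intermediate
4 | (R)-tert-butyl(dimethyl)(oct-7-en-4-yloxy)silane | C=CCC[C@H](O[Si](C)(C)C(C)(C)C)CCC | intermediate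
5 | diethyl[(5R)-5-(TBSO)octyl]borane | CCB(CC)CCCC[C@H](O[Si](C)(C)C(C)(C)C)CCC | intermediate
6 | bis[(5R)-5-(TBSO)octyl]zinc | [Zn](CCCC[C@H](O[Si](C)(C)C(C)(C)C)CCC)CCCC[C@H](O[Si](C)(C)C(C)(C)C)CCC | intermediate
7 | cyclohex-2-en-1-one | O=C1C=CCCC1 | starting material
8 | allyl acetate | C=CCOC(C)=O | starting material
9 | alkylzinc enolate of (3R)-3-[(5R)-5-(TBSO)octyl]cyclohexanone | [Zn](CCCC[C@H](O[Si](C)(C)C(C)(C)C)CCC)OC1=C[C@H](CCCC[C@H](O[Si](C)(C)C(C)(C)C)CCC)CCC1 | intermediate
10 | (2S,3R)-2-allyl-3-[(5R)-5-(TBSO)octyl]cyclohexan-1-one | O=C1CCC[C@@H](CCCC[C@H](O[Si](C)(C)C(C)(C)C)CCC)[C@@H]1CC=C | intermediate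
11 | 2-{(1S,2R)-2-[(5R)-5-(TBSO)octyl]-6-oxocyclohexyl}acetaldehyde | O=C1CCC[C@@H](CCCC[C@H](O[Si](C)(C)C(C)(C)C)CCC)[C@@H]1CC=O | intermediate
12 | (4R)-4-[(5R)-5-(TBSO)octyl]-4,5,6,7-tetrahydro-1-benzofuran | c1cc2c(o1)CCC[C@H]2CCCC[C@H](O[Si](C)(C)C(C)(C)C)CCC | intermediate
13 | 2-lithio derivative of 12 | [Li]c1cc2c(o1)CCC[C@H]2CCCC[C@H](O[Si](C)(C)C(C)(C)C)CCC | intermediate
14 | (4R)-4-[(5R)-5-(TBSO)octyl]-4,5,6,7-tetrahydro-1-benzofuran-2-carbaldehyde | O=Cc1cc2c(o1)CCC[C@H]2CCCC[C@H](O[Si](C)(C)C(C)(C)C)CCC | intermediate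
15 | (R)-2-methylpropane-2-sulfinamide | CC(C)(C)[S@@](=O)N | starting material
16 | (R,E)-N-sulfinyl aldimine of 14 | CC(C)(C)[S@@](=O)/N=C/c1cc2c(o1)CCC[C@H]2CCCC[C@H](O[Si](C)(C)C(C)(C)C)CCC | intermediate
17 | (R)-sulfinamide of the (1S)-1-(furan-2-yl)ethylamine | CC(C)(C)[S@@](=O)N[C@@H](C)c1cc2c(o1)CCC[C@H]2CCCC[C@H](O[Si](C)(C)C(C)(C)C)CCC | intermediate
18 | N-Bus (1S)-1-(furan-2-yl)ethylamine | CC(C)(C)S(=O)(=O)N[C@@H](C)c1cc2c(o1)CCC[C@H]2CCCC[C@H](O[Si](C)(C)C(C)(C)C)CCC | intermediate
19 | (Z)-2-ylidene-cyclohexanone enedione, N-Bus (S)-amine | CC(C)(C)S(=O)(=O)N[C@@H](C)C(=O)/C=C1\C(=O)CCC[C@H]1CCCC[C@H](O[Si](C)(C)C(C)(C)C)CCC | intermediate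
20 | (2S,5R)-1-Bus-8a-hydroxy-5-[(5R)-5-(TBSO)octyl]-2-methyl-1,5,6,7,8,8a-hexahydroquinolin-3(2H)-one (C8a configuration open, lost on ionisation) | O=C1C=C2[C@H](CCCC[C@H](O[Si](C)(C)C(C)(C)C)CCC)CCCC2(O)N(S(=O)(=O)C(C)(C)C)[C@H]1C | intermediate
21 | N-sulfonyliminium cation from 20 (N1=C8a) | O=C1C=C2[C@H](CCCC[C@H](O[Si](C)(C)C(C)(C)C)CCC)CCCC2=[N+](S(=O)(=O)C(C)(C)C)[C@H]1C | intermediate
22 | (2S,5R,8aS)-1-Bus-5-[(5R)-5-(TBSO)octyl]-2-methyl-1,5,6,7,8,8a-hexahydroquinolin-3(2H)-one | O=C1C=C2[C@H](CCCC[C@H](O[Si](C)(C)C(C)(C)C)CCC)CCC[C@@H]2N(S(=O)(=O)C(C)(C)C)[C@H]1C | intermediate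
23 | (2S,3S,5R,8aS)-1-Bus-5-[(5R)-5-(TBSO)octyl]-2-methyl-1,2,3,5,6,7,8,8a-octahydroquinolin-3-ol | O[C@H]1C=C2[C@H](CCCC[C@H](O[Si](C)(C)C(C)(C)C)CCC)CCC[C@@H]2N(S(=O)(=O)C(C)(C)C)[C@H]1C | intermediate
24 | (2S,3S,4aR,5R,8aS)-1-Bus-5-[(5R)-5-(TBSO)octyl]-2-methyldecahydroquinolin-3-ol | O[C@H]1C[C@@H]2[C@H](CCCC[C@H](O[Si](C)(C)C(C)(C)C)CCC)CCC[C@@H]2N(S(=O)(=O)C(C)(C)C)[C@H]1C | intermediate
25 | (E)-oct-2-enoic acid | CCCCC/C=C/C(=O)O | starting material
26 | N-Bus O-TBS (E)-oct-2-enoate of 24 | CCCCC/C=C/C(=O)O[C@H]1C[C@@H]2[C@H](CCCC[C@H](O[Si](C)(C)C(C)(C)C)CCC)CCC[C@@H]2N(S(=O)(=O)C(C)(C)C)[C@H]1C | intermediate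
27 | N–H O-TBS (E)-oct-2-enoate | CCCCC/C=C/C(=O)O[C@H]1C[C@@H]2[C@H](CCCC[C@H](O[Si](C)(C)C(C)(C)C)CCC)CCC[C@@H]2N[C@H]1C | intermediate
28 | (2S,3S,4aR,5R,8aS)-5-[(5R)-5-hydroxyoctyl]-2-methyldecahydroquinolin-3-yl (E)-oct-2-enoate | CCCCC/C=C/C(=O)O[C@H]1C[C@@H]2[C@H](CCCC[C@H](O)CCC)CCC[C@@H]2N[C@H]1C | target

Total step count: 13. Longest linear sequence: 13 steps (1 → 28).

**Steps most likely to fail**

Step 9. Three things may go wrong.
- The hindered sulfonamide may close onto the ketone incompletely, with the ring–chain equilibrium on the open side.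
- The ring may aromatise by loss of sulfinate.
- The bulk of the C2 methyl may steer hydride transfer to the opposite face.

The fallback sets out from 17 and comes back at 24. Compound 17 is oxidised as in step 9, but 20 is taken on without silane. Catalytic camphorsulfonic acid and 4 Å molecular sieves in CH2Cl2 should dehydrate it through 21 to the cross-conjugated N-sulfonyl dienone F1. Luche reduction, again anti to the C2 methyl, should give the dienol F2. Hydrogenation with [Ir(cod)(PCy3)(py)]PF6 bound to O3–H should then saturate both C4=C4a and C8=C8a from the O3 face. In this way H4a and H8a are both delivered by the directing group instead of an external hydride, and 24 results.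

Step 11. Possible problems are slow turnover at the hindered trisubstituted alkene, loss of direction by competing binding of the sulfonyl oxygens, and isomerisation of the allylic alcohol to the ketone. The fallback sets out from 22 and comes back at 24. The order of the two reductions is reversed, and the shape of the substrate replaces the directing group. Heterogeneous hydrogenation of the enone (H2, Pd/C, EtOAc) should add hydrogen from the face that carries the axial H8a and H5, opposite the tert-butyl group of the sulfonamide, to give the saturated ketone F3. Equatorial attack of LiBH(s-Bu)3 (THF, −78 °C) on F3 should then give the axial, 2,3-cis alcohol 24.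

Step 4. Possible problems are incomplete boron–zinc exchange with competing ethyl transfer, erosion of enantioselectivity with the long functionalised chain, and sluggish allylation of the zinc enolate. The fallback sets out from 4, comes back at 12 and bypasses steps 3 to 5.
- Commercial 6,7-dihydro-1-benzofuran-4(5H)-one F4 is converted with LiN(SiMe3)2 and PhNTf2 (THF, −78 °C) to the enol triflate F5.
- Compound 4 is hydroborated with 9-BBN-H to the B-alkyl borane F6.
- Suzuki–Miyaura coupling of F5 and F6 (PdCl2(dppf), Cs2CO3, DMF/THF/H2O) should give the 4-alkyl-6,7-dihydrobenzofuran F7.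
- Asymmetric hydrogenation of the trisubstituted ring alkene with the enantiomer of [Ir(cod)(tBu-PHOX)]BArF that leads to 4R (H2, CH2Cl2) should give 12, with C5 now set by the hydrogenation catalyst.

**Further compounds**
F1 | step 9 | (2S,5R)-1-Bus-5-[(5R)-5-(TBSO)octyl]-2-methyl-1,5,6,7-tetrahydroquinolin-3(2H)-one | O=C1C=C2[C@H](CCCC[C@H](O[Si](C)(C)C(C)(C)C)CCC)CCC=C2N(S(=O)(=O)C(C)(C)C)[C@H]1C
F2 | step 9 | (2S,3S,5R)-1-Bus-5-[(5R)-5-(TBSO)octyl]-2-methyl-1,2,3,5,6,7-hexahydroquinolin-3-ol | O[C@H]1C=C2[C@H](CCCC[C@H](O[Si](C)(C)C(C)(C)C)CCC)CCC=C2N(S(=O)(=O)C(C)(C)C)[C@H]1C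
F3 | step 11 | (2S,4aR,5R,8aS)-1-Bus-5-[(5R)-5-(TBSO)octyl]-2-methyloctahydroquinolin-3(2H)-one | O=C1C[C@@H]2[C@H](CCCC[C@H](O[Si](C)(C)C(C)(C)C)CCC)CCC[C@@H]2N(S(=O)(=O)C(C)(C)C)[C@H]1C
F4 | step 4 | 6,7-dihydro-1-benzofuran-4(5H)-one (commercial) | O=C1CCCc2occc12
F5 | step 4 | 6,7-dihydro-1-benzofuran-4-yl trifluoromethanesulfonate | O=S(=O)(OC1=CCCc2occc12)C(F)(F)F
F6 | step 4 | 9-[(5R)-5-(TBSO)octyl]-9-borabicyclo[3.3.1]nonane | B1(CCCC[C@H](O[Si](C)(C)C(C)(C)C)CCC)C2CCCC1CCC2
F7 | step 4 | 4-[(5R)-5-(TBSO)octyl]-6,7-dihydro-1-benzofuran | C1(CCCC[C@H](O[Si](C)(C)C(C)(C)C)CCC)=CCCc2occc12
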